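**Strategy**

The drimane core is cut at the C3–C4 bond of ring A (drimane numbering). Ring B of the target (C5–C10, with H-5, the C8-methyl 7,8-alkene and the substituted C9) is the ring of (R)-carvone, and the gem-dimethyl carbon C4 is its isopropenyl carbon. In one operation, acid turns that isopropenyl group into the C4 cation, which is trapped at the silicon-bearing carbon of a Z vinylsilane on C10; ring A closes as a trans-decalin and a 2,3-alkene is left. The precursor is carvone carrying at C10 a methyl group and, anti to the isopropenyl group, a (Z)-3-(trimethylsilyl)allyl chain. Drimenol and its caffeate follow.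

Key step: step 4

Assumption: the transient carbocations of step 4 are treated as mechanism and carry no compound number; the caffeate is built by a protecting-group-free malonate route from 3,4-dihydroxybenzaldehyde instead of from caffeic acid.

**Route**

Step 1
Reactants: 1 (R)-(−)-carvone; 2 iodomethane
Product: 4 (5R,6RS)-6-methylcarvone, via lithium dienolate 3 (not isolated)
Conditions: LiN(iPr)2 (1.05 equiv), THF, −78 °C; then MeI, −78 → 0 °C
Reagents that add atoms: none
Why: Kinetic deprotonation at the α' CH2 (the future C10) gives the cross-conjugated enolate, which is C-methylated (enolate alkylation); the new centre forms as an epimer mixture that step 2 erases.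

Step 2
Reactants: 4 (5R,6RS)-6-methylcarvone; 5 3-bromo-1-(trimethylsilyl)propyne
Product: 7 (5S,6S)-6-methyl-6-[3-(trimethylsilyl)prop-2-ynyl]carvone, via lithium enolate 6 (not isolated)
Conditions: LiN(iPr)2 (1.1 equiv), THF, −78 → 0 °C; then 5, −78 °C → rt
Reagents that add atoms: none
Why: Both epimers of 4 give the same tetrasubstituted enolate, which is alkylated by the propargylic bromide on the face anti to the neighbouring isopropenyl group (enolate alkylation, substrate control), so the quaternary centre (future C10) carries methyl cis and chain trans to isopropenyl.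

Step 3
Reactants: 7 (5S,6S)-6-methyl-6-[3-(trimethylsilyl)prop-2-ynyl]carvone
Product: 8 (5S,6S)-6-methyl-6-[(Z)-3-(trimethylsilyl)allyl]carvone
Conditions: H2 (1 atm), Pd/CaCO3 poisoned with Pb(OAc)2, quinoline, EtOAc, rt, stopped at 1 equiv H2
Reagents that add atoms: none
Why: Syn addition of hydrogen on the poisoned palladium surface gives the Z alkene (alkyne semi-hydrogenation), and the alkyne binds much more strongly than the isopropenyl and enone alkenes, which should survive.

Step 4
Reactants: 8 (5S,6S)-6-methyl-6-[(Z)-3-(trimethylsilyl)allyl]carvone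
Product: 9 (5S,10S)-11-nordrima-2,7-dien-9-one
Conditions: CF3SO3H (2–3 equiv), CH2Cl2, −78 → −20 °C; then aq NaHCO3
Reagents that add atoms: none
Why: Triflic acid protonates the isopropenyl CH2 in the Markovnikov sense to give the tertiary C4 cation, while the O-protonated enone keeps the 7,8-alkene out of play; the cation is attacked by the silicon-bearing C3 of the vinylsilane (ipso attack), and the resulting C2 cation, stabilised by the β C–Si bond, loses the silyl group to triflate and leaves the 2,3-alkene. The closest known reaction type is the vinylsilane-terminated cation–alkene cyclization. Ring A closes in the 6-endo-trig mode with both vinylsilane carbons in the ring, which is why the Z geometry is needed: C1 and C4 must end up cis on the new ring alkene. No stereocentre is created (C4 becomes the gem-dimethyl carbon), and the trans ring fusion follows from the trans-diequatorial arms fixed in step 2, joined through a chair-like transition state. The selectivity that matters is C–C bond formation at C3 ahead of protodesilylation and ahead of loss of H-5 from the C4 cation; it should be secured by the higher proton affinity of the 1,1-disubstituted alkene compared with the vinylsilane, by the β-silicon effect that directs attack to C3, and by the low temperature. The quaternary C10 rules out aromatisation of ring B.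

Step 5
Reactants: 9 (5S,10S)-11-nordrima-2,7-dien-9-one
Product: 10 (5S,10S)-11-nordrim-7-en-9-one
Conditions: H2 (1–3 atm), (Ph3P)3RhCl (5 mol%), benzene/EtOH, rt
Reagents that add atoms: none
Why: Homogeneous hydrogenation with chlorotris(triphenylphosphine)rhodium should reduce the cis-disubstituted 2,3-alkene and leave the trisubstituted conjugated 7,8-alkene and the ketone; no stereocentre is formed.

Step 6
Reactants: 10 (5S,10S)-11-nordrim-7-en-9-one
Product: 11 (5S,10S)-drima-7,9(11)-diene
Conditions: Ph3PCH3Br, KOtBu, toluene, 90–110 °C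
Reagents that add atoms: methyltriphenylphosphonium bromide, C[P+](c1ccccc1)(c1ccccc1)c1ccccc1.[Br-]
Why: Wittig methylenation with the ylide at elevated temperature is the usual answer to a hindered ketone, and the quaternary C10 leaves no α-hydrogen on that side; no stereocentre is formed.

Step 7
Reactants: 11 (5S,10S)-drima-7,9(11)-diene
Product: 13 (−)-drimenol, via B-drimenyl-9-BBN 12 (not isolated)
Conditions: 9-BBN (9-borabicyclo[3.3.1]nonane), THF, 0 °C → rt; then NaOH, H2O2, H2O, 0 °C → rt
Reagents that add atoms: hydrogen peroxide, OO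
Why: Hydroboration–oxidation: the bulky borane should select the exocyclic 1,1-disubstituted alkene over the trisubstituted 7,8-alkene and put boron on C11, with hydrogen delivered to C9 from the α face opposite the axial C10 methyl (C9 = S, CH2OH β), and oxidation proceeds with retention.

Step 8
Reactants: 13 (−)-drimenol; 14 Meldrum's acid
Product: 15 drimenyl hydrogen malonate
Conditions: toluene, 110 °C
Reagents that add atoms: none
Why: Alcoholysis of Meldrum's acid with loss of acetone acylates the primary alcohol under neutral conditions to the malonic half-ester; the 7,8-alkene and the three stereocentres are not touched.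

Step 9
Reactants: 15 drimenyl hydrogen malonate; 16 3,4-dihydroxybenzaldehyde
Product: 18 drimenyl (E)-caffeate (target), via arylidenemalonic half-ester 17 (not isolated)
Conditions: pyridine, piperidine (cat.), N2, rt → 50 °C; cold dilute aqueous citric acid work-up
Reagents that add atoms: none
Why: Knoevenagel–Doebner condensation: the half-ester condenses with the aldehyde and decarboxylates to the thermodynamically preferred (E)-cinnamate, and the free catechol is tolerated, so no protecting group is needed.

**Compound list**

1 | (R)-(−)-carvone, (5R)-2-methyl-5-(prop-1-en-2-yl)cyclohex-2-en-1-one | CC1=CC[C@H](CC1=O)C(C)=C | starting material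
2 | iodomethane | CI | starting material
3 | lithium dienolate of 1 (not isolated): lithium (5R)-2-methyl-5-(prop-1-en-2-yl)cyclohexa-1(6),2-dien-1-olate | [Li]OC1=C[C@H](C(C)=C)CC=C1C | intermediate
4 | 6-methylcarvone: (5R,6RS)-2,6-dimethyl-5-(prop-1-en-2-yl)cyclohex-2-en-1-one, mixture of C6 epimers | CC1=CC[C@@H](C(C)=C)C(C)C1=O | intermediate
5 | 3-bromo-1-(trimethylsilyl)propyne | C[Si](C)(C)C#CCBr | starting material
6 | lithium enolate of 4 (not isolated): lithium (5S)-2,6-dimethyl-5-(prop-1-en-2-yl)cyclohexa-1(6),2-dien-1-olate | [Li]OC1=C(C)[C@H](C(C)=C)CC=C1C | intermediate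
7 | (5S,6S)-2,6-dimethyl-5-(prop-1-en-2-yl)-6-[3-(trimethylsilyl)prop-2-yn-1-yl]cyclohex-2-en-1-one | CC1=CC[C@@H](C(C)=C)[C@](C)(CC#C[Si](C)(C)C)C1=O | intermediate
8 | (5S,6S)-2,6-dimethyl-5-(prop-1-en-2-yl)-6-[(2Z)-3-(trimethylsilyl)prop-2-en-1-yl]cyclohex-2-en-1-one (chain anti to isopropenyl) | CC1=CC[C@@H](C(C)=C)[C@](C)(C/C=C\[Si](C)(C)C)C1=O | intermediate
9 | (5S,10S)-11-nordrima-2,7-dien-9-one: (4aS,8aS)-2,5,5,8a-tetramethyl-4a,5,8,8a-tetrahydronaphthalen-1(4H)-one | CC1=CC[C@H]2C(C)(C)C=CC[C@]2(C)C1=O | intermediate
10 | (5S,10S)-11-nordrim-7-en-9-one: (4aS,8aS)-2,5,5,8a-tetramethyl-4a,5,6,7,8,8a-hexahydronaphthalen-1(4H)-one | CC1=CC[C@H]2C(C)(C)CCC[C@]2(C)C1=O | intermediate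
11 | (5S,10S)-drima-7,9(11)-diene: (4aS,8aS)-2,5,5,8a-tetramethyl-1-methylidene-1,4,4a,5,6,7,8,8a-octahydronaphthalene | CC1=CC[C@H]2C(C)(C)CCC[C@]2(C)C1=C | intermediate
12 | B-drimenyl-9-BBN (not isolated): 9-{[(1S,4aS,8aR)-2,5,5,8a-tetramethyl-1,4,4a,5,6,7,8,8a-octahydronaphthalen-1-yl]methyl}-9-borabicyclo[3.3.1]nonane | CC1=CC[C@H]2C(C)(C)CCC[C@]2(C)[C@H]1CB1C2CCCC1CCC2 | intermediate
13 | (−)-drimenol: [(1S,4aS,8aS)-2,5,5,8a-tetramethyl-1,4,4a,5,6,7,8,8a-octahydronaphthalen-1-yl]methanol | CC1=CC[C@H]2C(C)(C)CCC[C@]2(C)[C@H]1CO | intermediate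
14 | Meldrum's acid, 2,2-dimethyl-1,3-dioxane-4,6-dione | CC1(C)OC(=O)CC(=O)O1 | starting material
15 | drimenyl hydrogen malonate: 3-oxo-3-{[(1S,4aS,8aS)-2,5,5,8a-tetramethyl-1,4,4a,5,6,7,8,8a-octahydronaphthalen-1-yl]methoxy}propanoic acid | CC1=CC[C@H]2C(C)(C)CCC[C@]2(C)[C@H]1COC(=O)CC(O)=O | intermediate
16 | 3,4-dihydroxybenzaldehyde | O=Cc1ccc(O)c(O)c1 | starting material
17 | arylidenemalonic half-ester (not isolated): 2-(3,4-dihydroxybenzylidene)malonic acid mono-drimenyl ester, alkene geometry not controlled | CC1=CC[C@H]2C(C)(C)CCC[C@]2(C)[C@H]1COC(=O)C(=Cc1ccc(O)c(O)c1)C(O)=O | intermediate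
18 | drimenyl (E)-caffeate: [(1S,4aS,8aS)-2,5,5,8a-tetramethyl-1,4,4a,5,6,7,8,8a-octahydronaphthalen-1-yl]methyl (2E)-3-(3,4-dihydroxyphenyl)prop-2-enoate | CC1=CC[C@H]2C(C)(C)CCC[C@]2(C)[C@H]1COC(=O)/C=C/c1ccc(O)c(O)c1 | target

**Count**

Total steps: 9. Longest linear sequence: 9 steps (1 → 18).

**Steps most likely to fail**

Step 4. Protonation of the vinylsilane (protodesilylation) or loss of H-5 from the C4 cation may outrun ring closure, which would leave uncyclized material or scramble C5. The fallback sets out from 7 and comes back at 9, and forms the same C3–C4 bond without a carbocation. The silyl group of 7 is removed with K2CO3 in MeOH to give the terminal alkyne (5S,6S)-6-methyl-6-(prop-2-ynyl)carvone F1. This is iodinated with N-iodosuccinimide and catalytic AgNO3 in acetone to the iodoalkyne (5S,6S)-6-(3-iodoprop-2-ynyl)-6-methylcarvone F2. Syn reduction with diimide (2-nitrobenzenesulfonyl hydrazide, Et3N) should give the vinyl iodide (5S,6S)-6-[(Z)-3-iodoallyl]-6-methylcarvone F3. A reductive Heck cyclization (Pd(OAc)2, PPh3, HCO2Na, Et4NCl, DMF, 80 °C) then joins C3 to C4 by 6-exo-trig carbopalladation of the isopropenyl group. The neopentyl-type alkylpalladium has no β-hydrogen and is reduced by formate to the second C4 methyl group, giving 9.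

Step 7. Hydrogen may be delivered to C9 from the β face, the borane may attack the 7,8-alkene, or the conjugated diene may react sluggishly. The fallback sets out from 10, comes back at 13 and replaces steps 6 and 7. Dimethylsulfonium methylide (Me3SI, nBuLi, THF) should add to the C9 carbonyl from the α face (Corey–Chaykovsky epoxidation) to give the vinyl oxirane (5S,9S,10S)-9,11-epoxydrim-7-ene F4, with the C9–O bond on the β face. Palladium-catalysed formate hydrogenolysis (Pd2(dba)3, nBu3P, HCO2H, Et3N, dioxane) opens the allylic C9–O bond with inversion. Hydride is then transferred from the metal to C9 on the α face while the 7,8-alkene stays in place, so 13 results from a stereospecific path.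

Step 6. The ylide may fail to add to a carbonyl flanked by the quaternary C10 and the C8 methyl, or may act as a base at C6, so that ketone is returned. The fallback sets out from 10 and comes back at 11 by a Peterson olefination. Me3SiCH2Li with CeCl3 in THF adds 1,2 to the ketone to give the β-hydroxysilane (1S,4aS,8aS)-2,5,5,8a-tetramethyl-1-[(trimethylsilyl)methyl]-1,4,4a,5,6,7,8,8a-octahydronaphthalen-1-ol F5 (either C9 epimer serves). KH in THF then brings about syn elimination to the exocyclic alkene of 11.

**Further compounds**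

F1 | step 4 | (5S,6S)-2,6-dimethyl-5-(prop-1-en-2-yl)-6-(prop-2-yn-1-yl)cyclohex-2-en-1-one | CC1=CC[C@@H](C(C)=C)[C@](C)(CC#C)C1=O
F2 | step 4 | (5S,6S)-6-(3-iodoprop-2-yn-1-yl)-2,6-dimethyl-5-(prop-1-en-2-yl)cyclohex-2-en-1-one | CC1=CC[C@@H](C(C)=C)[C@](C)(CC#CI)C1=O
F3 | step 4 | (5S,6S)-6-[(2Z)-3-iodoprop-2-en-1-yl]-2,6-dimethyl-5-(prop-1-en-2-yl)cyclohex-2-en-1-one | CC1=CC[C@@H](C(C)=C)[C@](C)(C/C=C\I)C1=O
F4 | step 7 | (5S,9S,10S)-9,11-epoxydrim-7-ene (spiro-oxirane, oxygen on the β face) | CC1=CC[C@H]2C(C)(C)CCC[C@]2(C)[C@]13CO3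
F5 | step 6 | (1S,4aS,8aS)-2,5,5,8a-tetramethyl-1-[(trimethylsilyl)methyl]-1,4,4a,5,6,7,8,8a-octahydronaphthalen-1-ol | CC1=CC[C@H]2C(C)(C)CCC[C@]2(C)[C@]1(O)C[Si](C)(C)C
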